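A small reagent charge, twice the substrate charge, has to serve a chain in which each tris adduct costs 3 reagent.

    substrate + reagent → first product (k1 = 0.215 L mol⁻¹ h⁻¹)
    reagent + tris adduct ⇌ tetra adduct (K2 = 7.70 L mol⁻¹, k2 = 0.958 L mol⁻¹ h⁻¹)
    reagent + double product → tris adduct (k3 = 0.422 L mol⁻¹ h⁻¹)
    reagent + first product → double product (k4 = 0.148 L mol⁻¹ h⁻¹)

| flask | substrate | reagent | time | remark |
|---|---|---|---|---|
| noon | 0.072 M | 0.144 M | 10 d | everything together at the start |
| summer | 0.072 M (in portions, 3, over 8.0 d) | 0.144 M | 10 d | first portion at the start, last at 8.0 d |
| dawn | 0.072 M (fed, over 8.0 d) | 0.144 M | 10 d | all else is in the flask from the start; the feed brings no volume worth counting |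
| spring | 0.072 M | 0.144 M (fed, over 8.0 d) | 10 d | all else is in the flask from the start; the feed brings no volume worth counting |

* the flask that comes out highest in amount of tris adduct, in percent of the substrate charged; "all alike" if 1.5 percentage points covers them all (noon / summer / dawn / spring / all alike)
* amount of tris adduct at the end, in percent of the substrate charged, noon
* amount of tris adduct at the end, in percent of the substrate charged, summer
* amount of tris adduct at the end, in percent of the substrate charged, dawn
* amount of tris adduct at the end, in percent of the substrate charged, spring

We count fractions of the substrate charge: a substrate, m first product, d double product, t tris adduct, b free reagent. Were the reagent to end wholly in tris adduct, noon would reach 66.7%. To tighten this we freeze one ratio. The step consuming double product has a larger constant than the step making it, so we treat double product as a quasi-steady intermediate and hold d/m at the frozen ratio ρ, k4/k3, 0.351. The substrate and reagent balances, leaving tetra adduct aside, then give t = [1 + (1 + 2ρ)a − (1 + ρ)b]/(2 + ρ).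

On the clock τ = k1·cA·time, noon reaches 3.72, and reagent decays at a relative rate that starts at 1. With the frozen ratio that rate is a + 2(k4/k1)m, and 1.38 is close to 1 + ρ, 1.35, so it is near 1 − t, and we take it to stay between 1 and 0.5, which asks that t stay below 0.5. The fast case leaves b = 0.0487 and a = 0.142, which under that assumption puts noon no higher than 50.0%. The slow case leaves b = 0.312; we take a as zero and count tetra adduct, which holds 4 reagent, in both balances at K2·[reagent] per tris adduct, since the forward half-life of tris adduct by that step as charged, 0.21 d, is shorter than 10 d, and under the same assumption this puts noon no lower than 19.3%.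

The forecast chose noon, reasoning that “the all-at-once flask gets the most reagent-time exposure”. Its noon range, 33% to 42%, lies inside our bracket, and so does the simulated noon value.

| Flask | Forecast | Simulation |
|---|---|---|
| noon | 37.5% | 37.8% |
| summer | 29% | 29.1% |
| dawn | 27% | 28.7% |
| spring | 27% | 24.1% |

Noon has not come to rest at 10 d: 6.6% of its reagent stands free. By 100 d that reagent reads 0%, tetra adduct reads 0%, and tris adduct has risen to 47.8%. With b at zero and noon's remaining substrate of 8.31%, the formula gives 48.6%. Summer at the same time holds 12.1% substrate, for which the formula gives 51.3%, and its tris adduct stands at 51.3%.

The numbers of this flask are invented; what happens was integrated by code.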